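**Strategy**

Everything rests on ring C of the lower (epicatechin) unit (O1, C2, C3, C4, C4a, C8a), which is grown from a five-membered ring. A cis-2-aryl-3-(hydroxymethyl)-2,3-dihydrobenzofuran, made by enantioselective carbene C–H insertion, is activated at its exocyclic CH2. The key step exploits the electron-rich phloroglucinol ring A beside the C3 carbinol: carbon C4a migrates from C3 to the CH2 (the later C4) through a phenonium ion and water enters at C3 with inversion, which gives the pyran ring and its 2,3-cis (2R,3R) pattern in one operation. Bromine at C8 then steers two Friedel–Crafts couplings with a catechin-derived C4 electrophile to C6; hydrogenolysis frees the trimer.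

Key step: step 7

Reading of the target: catechin-(4α→6)-catechin-(4α→6)-epicatechin; upper and middle units (2R,3S) with 3,4-trans C4 aryl groups, lower unit (2R,3R).

Assumption: one enantiomer of Rh2(PTTL)4 is taken to give the (2S,3R) ester 9 by analogy with simpler 2-(benzyloxy)aryl diazoacetates; that enantiomer is the one used.

Abbreviation: TFMB = [4-(trifluoromethyl)phenyl]methyl, a benzyl-type protecting group that is removed in the last step. It is used on ring A because its CH2 is electronically deactivated toward carbene insertion and because it is more stable to Lewis acid than a benzyl ether.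

**Route**

Step 1
Reactants: 1 2',4',6'-trihydroxyacetophenone (phloroacetophenone)
Product: 2 1-(2-hydroxy-4,6-bis{[4-(trifluoromethyl)phenyl]methoxy}phenyl)ethan-1-one
Conditions: 4-(trifluoromethyl)benzyl bromide (2.05 equiv), K2CO3 (2.2 equiv), DMF, 0 °C to rt
Reagents that add atoms: 4-(trifluoromethyl)benzyl bromide, FC(F)(F)c1ccc(CBr)cc1
Why: Williamson etherification takes the para hydroxyl and one ortho hydroxyl, while the last ortho hydroxyl is held in a hydrogen bond to the acetyl carbonyl and should stay free, which fixes the substitution pattern of ring A without a regiochemical question.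

Step 2
Reactants: 2 1-(2-hydroxy-4,6-bis{[4-(trifluoromethyl)phenyl]methoxy}phenyl)ethan-1-one; 3 3,4-bis(benzyloxy)benzyl chloride
Product: 4 1-(2-{[3,4-bis(benzyloxy)phenyl]methoxy}-4,6-bis{[4-(trifluoromethyl)phenyl]methoxy}phenyl)ethan-1-one
Conditions: K2CO3, n-Bu4NI (cat.), DMF, 70 °C
Reagents that add atoms: none
Why: Williamson etherification of the chelated phenol under more forcing conditions places the only electron-rich benzyl ether, the future C2 and ring B, on the oxygen that becomes O1.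

Step 3
Reactants: 4 1-(2-{[3,4-bis(benzyloxy)phenyl]methoxy}-4,6-bis{[4-(trifluoromethyl)phenyl]methoxy}phenyl)ethan-1-one
Product: 6 methyl 2-oxo-2-(2-{[3,4-bis(benzyloxy)phenyl]methoxy}-4,6-bis{[4-(trifluoromethyl)phenyl]methoxy}phenyl)acetate, via arylglyoxylic acid 5 (not isolated)
Conditions: SeO2, pyridine, 100 °C; filtration, aqueous citric acid work-up; then MeI, K2CO3, DMF, rt
Reagents that add atoms: selenium dioxide, O=[Se]=O; methyl iodide, CI
Why: Riley oxidation of the aryl methyl ketone in pyridine should run through the glyoxal to the arylglyoxylic acid, whose carboxylate is then O-methylated; the ether CH2 groups need far harsher conditions for oxidation by SeO2.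

Step 4
Reactants: 6 methyl 2-oxo-2-(2-{[3,4-bis(benzyloxy)phenyl]methoxy}-4,6-bis{[4-(trifluoromethyl)phenyl]methoxy}phenyl)acetate
Product: 8 methyl 2-diazo-2-(2-{[3,4-bis(benzyloxy)phenyl]methoxy}-4,6-bis{[4-(trifluoromethyl)phenyl]methoxy}phenyl)acetate, via tosylhydrazone 7 (not isolated)
Conditions: TsNHNH2, THF/MeOH, 60 °C; then DBU, CH2Cl2, rt
Reagents that add atoms: p-toluenesulfonyl hydrazide, Cc1ccc(cc1)S(=O)(=O)NN
Why: Condensation of the electrophilic α-keto ester with the hydrazide and base-induced loss of sulfinate (Bamford–Stevens reaction) is the standard entry to aryl diazoacetates.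

Step 5
Reactants: 8 methyl 2-diazo-2-(2-{[3,4-bis(benzyloxy)phenyl]methoxy}-4,6-bis{[4-(trifluoromethyl)phenyl]methoxy}phenyl)acetate
Product: 9 methyl (2S,3R)-2-[3,4-bis(benzyloxy)phenyl]-4,6-bis{[4-(trifluoromethyl)phenyl]methoxy}-2,3-dihydro-1-benzofuran-3-carboxylate (2,3-cis)
Conditions: Rh2(PTTL)4 (dirhodium tetrakis[N-phthaloyl-tert-leucinate], 1 mol %, the enantiomer that gives 9), toluene, −60 °C
Reagents that add atoms: none
Why: Intramolecular 1,5 C–H insertion of the dirhodium carbene into a benzylic C–H bond of an ortho ArCH2O group closes the five-membered ring; the electrophilic carbene inserts with build-up of positive charge at carbon, so the CH2 activated by the para oxygen of the 3,4-bis(benzyloxy)phenyl ring should react in strong preference to the CF3-deactivated CH2 on the other side, and for this substrate class the concerted insertion is known to give the 2,3-cis ester with C2 and C3 fixed by the chiral carboxylate ligands.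

Step 6
Reactants: 9 methyl (2S,3R)-2-[3,4-bis(benzyloxy)phenyl]-4,6-bis{[4-(trifluoromethyl)phenyl]methoxy}-2,3-dihydro-1-benzofuran-3-carboxylate
Product: 10 [(2S,3S)-2-[3,4-bis(benzyloxy)phenyl]-4,6-bis{[4-(trifluoromethyl)phenyl]methoxy}-2,3-dihydro-1-benzofuran-3-yl]methanol (2,3-cis)
Conditions: i-Bu2AlH, CH2Cl2, −78 °C; Rochelle salt work-up
Reagents that add atoms: none
Why: Hydride reduction of the ester with i-Bu2AlH at low temperature is non-basic and should leave the epimerisable C3 centre and the cis relationship intact.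

Step 7
Reactants: 10 [(2S,3S)-2-[3,4-bis(benzyloxy)phenyl]-4,6-bis{[4-(trifluoromethyl)phenyl]methoxy}-2,3-dihydro-1-benzofuran-3-yl]methanol
Product: 12 (2R,3R)-2-[3,4-bis(benzyloxy)phenyl]-5,7-bis{[4-(trifluoromethyl)phenyl]methoxy}chroman-3-ol (3',4'-di-O-benzyl-5,7-di-O-TFMB-(−)-epicatechin), via primary mesylate 11 (not isolated)
Conditions: Ms2O, i-Pr2NEt, CH2Cl2, −20 °C; then acetone/H2O (4:1), NaHCO3, 40 °C
Reagents that add atoms: water, O; methanesulfonic anhydride, CS(=O)(=O)OS(C)(=O)=O (its atoms stay only in 11)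
Why: Proposed new method: mesylate 11 ionises with anchimeric assistance of ring A, which is activated by O1 and by the two ether oxygens ortho and para to its ipso carbon (C3a of the dihydrobenzofuran, the later C4a); this carbon attacks the CH2 carbon from the rear in a 3-exo-tet closure to a spiro-cyclopropyl arenium (phenonium) ion, and water opens that ion at the secondary carbon C3 anti to the departing aryl bond, so that the C3–C4a bond is traded for C4–C4a and the six-membered ring (O1, C2, C3, C4, C4a, C8a) arises by a 1,2-aryl shift with gain of one ring atom. The closest known reaction type is the phenonium-ion (neophyl-type Wagner–Meerwein) solvolysis of 2-arylethyl sulfonates and the ring enlargement of benzo-fused cycloalkylmethyl cations by 1,2-aryl shift. C2 is not touched and keeps its spatial arrangement (S in 10 and R in 12 only through a change of priorities), while C3 is set by stereospecific inversion, which places the new hydroxyl cis to the 2-aryl group and gives the (2R,3R) epicatechin pattern. The step needs opening at C3 and not at CH2, and no hydride shift from C2 or ionisation of the C2–O1 bond: the secondary carbon carries more of the positive charge and its opening releases the strain of the fused three- and five-membered rings, attack at CH2 only returns 10, and the buffered medium should protect the benzylic C2–O1 bond and the benzyl-type ethers.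

Step 8
Reactants: 12 (2R,3R)-2-[3,4-bis(benzyloxy)phenyl]-5,7-bis{[4-(trifluoromethyl)phenyl]methoxy}chroman-3-ol
Product: 13 (2R,3R)-8-bromo-2-[3,4-bis(benzyloxy)phenyl]-5,7-bis{[4-(trifluoromethyl)phenyl]methoxy}chroman-3-ol
Conditions: NBS (1.0 equiv), CH2Cl2, −78 °C to 0 °C
Reagents that add atoms: N-bromosuccinimide, O=C1CCC(=O)N1Br
Why: Electrophilic aromatic bromination of 5,7-dialkoxyflavans is known to take place at C8 of ring A, which is far more nucleophilic than the catechol-ether ring and the CF3-bearing rings, and so caps this position.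

Step 9
Reactants: 14 (+)-catechin
Product: 15 5,7,3',4'-tetra-O-benzyl-(+)-catechin ((2R,3S)-5,7-bis(benzyloxy)-2-[3,4-bis(benzyloxy)phenyl]chroman-3-ol)
Conditions: BnBr, K2CO3, DMF, 0 °C to rt
Reagents that add atoms: benzyl bromide, BrCc1ccccc1
Why: Williamson etherification of the four phenols, which are far more acidic than the C3 alcohol, should leave the secondary hydroxyl free.

Step 10
Reactants: 15 5,7,3',4'-tetra-O-benzyl-(+)-catechin
Product: 16 (2R,3S)-8-bromo-5,7-bis(benzyloxy)-2-[3,4-bis(benzyloxy)phenyl]chroman-3-ol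
Conditions: NBS (1.0 equiv), CH2Cl2, −78 °C to 0 °C
Reagents that add atoms: N-bromosuccinimide, O=C1CCC(=O)N1Br
Why: Regioselective electrophilic aromatic bromination at C8 caps the more reactive ring-A position of the future upper and middle units.

Step 11
Reactants: 16 (2R,3S)-8-bromo-5,7-bis(benzyloxy)-2-[3,4-bis(benzyloxy)phenyl]chroman-3-ol
Product: 17 (2R,3S,4S)-8-bromo-5,7-bis(benzyloxy)-2-[3,4-bis(benzyloxy)phenyl]-4-(2-ethoxyethoxy)chroman-3-ol
Conditions: DDQ, 2-ethoxyethanol, CH2Cl2, rt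
Reagents that add atoms: 2-ethoxyethanol, CCOCCO
Why: DDQ abstracts hydride from the benzylic C4–H (oxidative C–H etherification) and the alcohol adds to the ring-A-stabilised cation; the configuration of this ether is of no consequence because C4 is ionised again in the couplings.

Step 12
Reactants: 17 (2R,3S,4S)-8-bromo-5,7-bis(benzyloxy)-2-[3,4-bis(benzyloxy)phenyl]-4-(2-ethoxyethoxy)chroman-3-ol; 13 (2R,3R)-8-bromo-2-[3,4-bis(benzyloxy)phenyl]-5,7-bis{[4-(trifluoromethyl)phenyl]methoxy}chroman-3-ol (3 equiv)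
Product: 18 dimer [8-bromo-5,7,3',4'-tetra-O-benzylcatechin]-(4α→6)-[8-bromo-3',4'-di-O-benzyl-5,7-di-O-TFMB-epicatechin]
Conditions: Me3SiOTf (0.2 equiv), CH2Cl2, −78 °C
Reagents that add atoms: none
Why: Me3SiOTf ionises the C4 ether to a cation stabilised by ring A (Friedel–Crafts benzylation); with C8 of 13 capped the only free activated position is C6, the arene adds anti to the C3 hydroxyl of the 2,3-trans cation and so sets the new C4 centre 3,4-trans (4α), and the excess of 13 should suppress attack of the cation on the free C6 of 17 or 18.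

Step 13
Reactants: 17 (2R,3S,4S)-8-bromo-5,7-bis(benzyloxy)-2-[3,4-bis(benzyloxy)phenyl]-4-(2-ethoxyethoxy)chroman-3-ol; 18 dimer (2 equiv)
Product: 19 protected trimer [8-bromo-5,7,3',4'-tetra-O-benzylcatechin]-(4α→6)-[8-bromo-5,7,3',4'-tetra-O-benzylcatechin]-(4α→6)-[8-bromo-3',4'-di-O-benzyl-5,7-di-O-TFMB-epicatechin]
Conditions: Me3SiOTf (0.2 equiv), CH2Cl2, −78 °C to −40 °C
Reagents that add atoms: none
Why: The same Friedel–Crafts benzylation now meets the only unsubstituted ring-A carbon of 18, C6 of its catechin unit, and anti attack on the cation again sets the new C4 centre 3,4-trans (4α).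

Step 14
Reactants: 19 protected trimer
Product: 20 catechin-(4α→6)-catechin-(4α→6)-epicatechin (CNP0163146.3)
Conditions: H2 (1 atm), Pd(OH)2/C, Et3N, THF/MeOH/H2O, rt
Reagents that add atoms: none
Why: Catalytic hydrogenolysis should cleave all benzyl and TFMB ethers and the three aryl–bromine bonds (Et3N takes up HBr) without touching the interflavan C–C bonds, the CF3 groups of the released arene or any stereocentre.

**Compound list**

1 | 2',4',6'-trihydroxyacetophenone (phloroacetophenone) | CC(=O)c1c(O)cc(O)cc1O | starting material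
2 | 1-(2-hydroxy-4,6-bis{[4-(trifluoromethyl)phenyl]methoxy}phenyl)ethan-1-one | CC(=O)c1c(O)cc(OCc2ccc(C(F)(F)F)cc2)cc1OCc1ccc(C(F)(F)F)cc1 | intermediate
3 | 3,4-bis(benzyloxy)benzyl chloride | ClCc1ccc(OCc2ccccc2)c(OCc2ccccc2)c1 | starting material
4 | 1-(2-{[3,4-bis(benzyloxy)phenyl]methoxy}-4,6-bis{[4-(trifluoromethyl)phenyl]methoxy}phenyl)ethan-1-one | CC(=O)c1c(OCc2ccc(OCc3ccccc3)c(OCc3ccccc3)c2)cc(OCc2ccc(C(F)(F)F)cc2)cc1OCc1ccc(C(F)(F)F)cc1 | intermediate
5 | 2-oxo-2-(2-{[3,4-bis(benzyloxy)phenyl]methoxy}-4,6-bis{[4-(trifluoromethyl)phenyl]methoxy}phenyl)acetic acid (formed in the flask, not isolated) | OC(=O)C(=O)c1c(OCc2ccc(OCc3ccccc3)c(OCc3ccccc3)c2)cc(OCc2ccc(C(F)(F)F)cc2)cc1OCc1ccc(C(F)(F)F)cc1 | intermediate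
6 | methyl 2-oxo-2-(2-{[3,4-bis(benzyloxy)phenyl]methoxy}-4,6-bis{[4-(trifluoromethyl)phenyl]methoxy}phenyl)acetate | COC(=O)C(=O)c1c(OCc2ccc(OCc3ccccc3)c(OCc3ccccc3)c2)cc(OCc2ccc(C(F)(F)F)cc2)cc1OCc1ccc(C(F)(F)F)cc1 | intermediate
7 | tosylhydrazone of 6 (C=N geometry not defined; formed in the flask, not isolated) | COC(=O)C(=NNS(=O)(=O)c1ccc(C)cc1)c1c(OCc2ccc(OCc3ccccc3)c(OCc3ccccc3)c2)cc(OCc2ccc(C(F)(F)F)cc2)cc1OCc1ccc(C(F)(F)F)cc1 | intermediate
8 | methyl 2-diazo-2-(2-{[3,4-bis(benzyloxy)phenyl]methoxy}-4,6-bis{[4-(trifluoromethyl)phenyl]methoxy}phenyl)acetate | COC(=O)C(=[N+]=[N-])c1c(OCc2ccc(OCc3ccccc3)c(OCc3ccccc3)c2)cc(OCc2ccc(C(F)(F)F)cc2)cc1OCc1ccc(C(F)(F)F)cc1 | intermediate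
9 | methyl (2S,3R)-2-[3,4-bis(benzyloxy)phenyl]-4,6-bis{[4-(trifluoromethyl)phenyl]methoxy}-2,3-dihydro-1-benzofuran-3-carboxylate | COC(=O)[C@@H]1c2c(OCc3ccc(C(F)(F)F)cc3)cc(OCc3ccc(C(F)(F)F)cc3)cc2O[C@@H]1c1ccc(OCc2ccccc2)c(OCc2ccccc2)c1 | intermediate
10 | [(2S,3S)-2-[3,4-bis(benzyloxy)phenyl]-4,6-bis{[4-(trifluoromethyl)phenyl]methoxy}-2,3-dihydro-1-benzofuran-3-yl]methanol | OC[C@@H]1c2c(OCc3ccc(C(F)(F)F)cc3)cc(OCc3ccc(C(F)(F)F)cc3)cc2O[C@@H]1c1ccc(OCc2ccccc2)c(OCc2ccccc2)c1 | intermediate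
11 | methanesulfonate of 10 (formed in the flask, not isolated) | CS(=O)(=O)OC[C@@H]1c2c(OCc3ccc(C(F)(F)F)cc3)cc(OCc3ccc(C(F)(F)F)cc3)cc2O[C@@H]1c1ccc(OCc2ccccc2)c(OCc2ccccc2)c1 | intermediate
12 | (2R,3R)-2-[3,4-bis(benzyloxy)phenyl]-5,7-bis{[4-(trifluoromethyl)phenyl]methoxy}chroman-3-ol | O[C@@H]1Cc2c(OCc3ccc(C(F)(F)F)cc3)cc(OCc3ccc(C(F)(F)F)cc3)cc2O[C@@H]1c1ccc(OCc2ccccc2)c(OCc2ccccc2)c1 | intermediate
13 | (2R,3R)-8-bromo-2-[3,4-bis(benzyloxy)phenyl]-5,7-bis{[4-(trifluoromethyl)phenyl]methoxy}chroman-3-ol | O[C@@H]1Cc2c(OCc3ccc(C(F)(F)F)cc3)cc(OCc3ccc(C(F)(F)F)cc3)c(Br)c2O[C@@H]1c1ccc(OCc2ccccc2)c(OCc2ccccc2)c1 | intermediate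
14 | (+)-catechin | O[C@H]1Cc2c(O)cc(O)cc2O[C@@H]1c1ccc(O)c(O)c1 | starting material
15 | 5,7,3',4'-tetra-O-benzyl-(+)-catechin | O[C@H]1Cc2c(OCc3ccccc3)cc(OCc3ccccc3)cc2O[C@@H]1c1ccc(OCc2ccccc2)c(OCc2ccccc2)c1 | intermediate
16 | 8-bromo-5,7,3',4'-tetra-O-benzyl-(+)-catechin | O[C@H]1Cc2c(OCc3ccccc3)cc(OCc3ccccc3)c(Br)c2O[C@@H]1c1ccc(OCc2ccccc2)c(OCc2ccccc2)c1 | intermediate
17 | (2R,3S,4S)-8-bromo-5,7-bis(benzyloxy)-2-[3,4-bis(benzyloxy)phenyl]-4-(2-ethoxyethoxy)chroman-3-ol | O[C@H]1[C@@H](OCCOCC)c2c(OCc3ccccc3)cc(OCc3ccccc3)c(Br)c2O[C@@H]1c1ccc(OCc2ccccc2)c(OCc2ccccc2)c1 | intermediate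
18 | dimer [8-bromo-tetra-O-benzylcatechin]-(4α→6)-[8-bromo-3',4'-di-O-benzyl-5,7-di-O-TFMB-epicatechin] | O[C@H]1[C@H](c3c(OCc5ccc(C(F)(F)F)cc5)c4C[C@@H](O)[C@@H](c5ccc(OCc6ccccc6)c(OCc6ccccc6)c5)Oc4c(Br)c3OCc3ccc(C(F)(F)F)cc3)c2c(OCc3ccccc3)cc(OCc3ccccc3)c(Br)c2O[C@@H]1c1ccc(OCc2ccccc2)c(OCc2ccccc2)c1 | intermediate
19 | protected tribromo trimer, catechin-(4α→6)-catechin-(4α→6)-epicatechin skeleton | O[C@H]1[C@H](c3c(OCc7ccccc7)c4[C@@H](c5c(OCc7ccc(C(F)(F)F)cc7)c6C[C@@H](O)[C@@H](c7ccc(OCc8ccccc8)c(OCc8ccccc8)c7)Oc6c(Br)c5OCc5ccc(C(F)(F)F)cc5)[C@H](O)[C@@H](c5ccc(OCc6ccccc6)c(OCc6ccccc6)c5)Oc4c(Br)c3OCc3ccccc3)c2c(OCc3ccccc3)cc(OCc3ccccc3)c(Br)c2O[C@@H]1c1ccc(OCc2ccccc2)c(OCc2ccccc2)c1 | intermediate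
20 | catechin-(4α→6)-catechin-(4α→6)-epicatechin (CNP0163146.3) | Oc1cc(O)c2c(c1)O[C@H](c1ccc(O)c(O)c1)[C@@H](O)[C@@H]2c1c(O)cc2c(c1O)[C@@H](c1c(O)cc3c(c1O)C[C@@H](O)[C@@H](c1ccc(O)c(O)c1)O3)[C@H](O)[C@@H](c1ccc(O)c(O)c1)O2 | target

Total step count: 14. Longest linear sequence: 11 steps (steps 1–8, then 12, 13 and 14).

**Steps most likely to fail**

1. Step 7 (Proposed new method). What may go wrong: capture of the phenonium ion at the primary carbon (return to the five-membered ring), hydride shift from C2 or elimination to flavenes, ionisation of the C2–O1 bond with loss of configuration, or acid cleavage of the ethers. The fallback uses only known chemistry and gives up the ring enlargement for this ring in order to secure material; it sets out from 15 and comes back to the route at 20. Compound 15 is oxidised with Dess–Martin periodinane (CH2Cl2, rt) to (2R)-5,7-bis(benzyloxy)-2-[3,4-bis(benzyloxy)phenyl]chroman-3-one F1. LiBH(s-Bu)3 (THF, −78 °C) should deliver hydride anti to the 2-aryl group and give 5,7,3',4'-tetra-O-benzyl-(−)-epicatechin F2. NBS (CH2Cl2, −78 °C) gives 8-bromo-5,7,3',4'-tetra-O-benzyl-(−)-epicatechin F3. F3 (in excess) is coupled with 17 under the conditions of step 12 to the all-benzyl dibromo dimer F4, a second coupling with 17 gives the all-benzyl tribromo trimer F5, and hydrogenolysis as in step 14 gives 20.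

2. Step 5. What may go wrong: insufficient facial discrimination by the chiral dirhodium catalyst, because the carbene carbon is flanked by two ortho substituents and is twisted out of the plane of ring A, so that the cis ester forms with low enantiomeric purity. The fallback replaces catalyst control by classical resolution; it sets out from 10 of insufficient enantiomeric purity and comes back to the route at enantiopure 10. The alcohol is esterified with (S)-O-acetylmandelic acid (DCC, DMAP, CH2Cl2, 0 °C) to the (S)-O-acetylmandelate of 10 F6, which is separated by crystallisation or chromatography from the diastereomeric (S)-O-acetylmandelate of ent-10 F7; hydrolysis of F6 (LiOH, THF/H2O) returns 10.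

3. Step 13. What may go wrong: slow attack by the hindered, bromine-deactivated C6 of 18, so that 17 condenses with itself at its own free C6 and the product 19 reacts further at the C6 of its upper unit. The fallback uses a fully capped electrophile; it sets out from 15 and comes back to the route at 20. Compound 15 is brominated twice (NBS, 2.2 equiv, CH2Cl2) to 6,8-dibromo-5,7,3',4'-tetra-O-benzyl-(+)-catechin F8 and oxidised (DDQ, 2-ethoxyethanol) to (2R,3S,4S)-6,8-dibromo-5,7-bis(benzyloxy)-2-[3,4-bis(benzyloxy)phenyl]-4-(2-ethoxyethoxy)chroman-3-ol F9, which can neither self-condense nor give a product that reacts on. Coupling of F9 with 18 (Me3SiOTf, CH2Cl2, −78 °C) gives the tetrabromo protected trimer F10, and hydrogenolysis as in step 14 gives 20.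

**Further compounds**

F1 | step 7 | (2R)-5,7-bis(benzyloxy)-2-[3,4-bis(benzyloxy)phenyl]chroman-3-one | O=C1Cc2c(OCc3ccccc3)cc(OCc3ccccc3)cc2O[C@@H]1c1ccc(OCc2ccccc2)c(OCc2ccccc2)c1
F2 | step 7 | 5,7,3',4'-tetra-O-benzyl-(−)-epicatechin | O[C@@H]1Cc2c(OCc3ccccc3)cc(OCc3ccccc3)cc2O[C@@H]1c1ccc(OCc2ccccc2)c(OCc2ccccc2)c1
F3 | step 7 | 8-bromo-5,7,3',4'-tetra-O-benzyl-(−)-epicatechin | O[C@@H]1Cc2c(OCc3ccccc3)cc(OCc3ccccc3)c(Br)c2O[C@@H]1c1ccc(OCc2ccccc2)c(OCc2ccccc2)c1
F4 | step 7 | all-benzyl dibromo dimer [8-bromo-tetra-O-benzylcatechin]-(4α→6)-[8-bromo-tetra-O-benzylepicatechin] | O[C@H]1[C@H](c3c(OCc5ccccc5)c4C[C@@H](O)[C@@H](c5ccc(OCc6ccccc6)c(OCc6ccccc6)c5)Oc4c(Br)c3OCc3ccccc3)c2c(OCc3ccccc3)cc(OCc3ccccc3)c(Br)c2O[C@@H]1c1ccc(OCc2ccccc2)c(OCc2ccccc2)c1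
F5 | step 7 | all-benzyl tribromo trimer | O[C@H]1[C@H](c3c(OCc7ccccc7)c4[C@@H](c5c(OCc7ccccc7)c6C[C@@H](O)[C@@H](c7ccc(OCc8ccccc8)c(OCc8ccccc8)c7)Oc6c(Br)c5OCc5ccccc5)[C@H](O)[C@@H](c5ccc(OCc6ccccc6)c(OCc6ccccc6)c5)Oc4c(Br)c3OCc3ccccc3)c2c(OCc3ccccc3)cc(OCc3ccccc3)c(Br)c2O[C@@H]1c1ccc(OCc2ccccc2)c(OCc2ccccc2)c1
F6 | step 5 | (S)-O-acetylmandelate of 10 | CC(=O)O[C@H](C(=O)OC[C@@H]1c2c(OCc3ccc(C(F)(F)F)cc3)cc(OCc3ccc(C(F)(F)F)cc3)cc2O[C@@H]1c1ccc(OCc2ccccc2)c(OCc2ccccc2)c1)c1ccccc1
F7 | step 5 | (S)-O-acetylmandelate of ent-10 | CC(=O)O[C@H](C(=O)OC[C@H]1c2c(OCc3ccc(C(F)(F)F)cc3)cc(OCc3ccc(C(F)(F)F)cc3)cc2O[C@H]1c1ccc(OCc2ccccc2)c(OCc2ccccc2)c1)c1ccccc1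
F8 | step 13 | 6,8-dibromo-5,7,3',4'-tetra-O-benzyl-(+)-catechin | O[C@H]1Cc2c(OCc3ccccc3)c(Br)c(OCc3ccccc3)c(Br)c2O[C@@H]1c1ccc(OCc2ccccc2)c(OCc2ccccc2)c1
F9 | step 13 | (2R,3S,4S)-6,8-dibromo-5,7-bis(benzyloxy)-2-[3,4-bis(benzyloxy)phenyl]-4-(2-ethoxyethoxy)chroman-3-ol | O[C@H]1[C@@H](OCCOCC)c2c(OCc3ccccc3)c(Br)c(OCc3ccccc3)c(Br)c2O[C@@H]1c1ccc(OCc2ccccc2)c(OCc2ccccc2)c1
F10 | step 13 | tetrabromo protected trimer (19 with bromine also at C6 of the upper unit) | O[C@H]1[C@H](c3c(OCc7ccccc7)c4[C@@H](c5c(OCc7ccc(C(F)(F)F)cc7)c6C[C@@H](O)[C@@H](c7ccc(OCc8ccccc8)c(OCc8ccccc8)c7)Oc6c(Br)c5OCc5ccc(C(F)(F)F)cc5)[C@H](O)[C@@H](c5ccc(OCc6ccccc6)c(OCc6ccccc6)c5)Oc4c(Br)c3OCc3ccccc3)c2c(OCc3ccccc3)c(Br)c(OCc3ccccc3)c(Br)c2O[C@@H]1c1ccc(OCc2ccccc2)c(OCc2ccccc2)c1
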